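**The decision.** You must decide whether midnight can go in as it stands, with equal charges of reagent and solid substrate, if first product is to finish ahead of double product.

common to all: solid substrate 0.16 M
- ochre: reagent 0.21 M; run made earlier
- amber: reagent 0.90 M; run made earlier
- midnight: reagent 0.160 M; time 2.5 min
- spring: reagent 0.640 M; time 2.5 min

| run | time / min | first product / % | solid substrate / % |
|---|---|---|---|
| ochre | 0.200 | 7.7 | 63.3 |
| ochre | 0.500 | 22.0 | 29.1 |
| ochre | 1.00 | 36.3 | 0 |
| ochre | 2.50 | 27.1 | 0 |
| amber | 0.667 | 45.1 | 0 |
| amber | 1.33 | 15.4 | 0.6 |
| amber | 2.00 | 6.3 | 0.1 |
| amber | 2.50 | 5.9 | 0 |

(readings scatter by 1 percentage point)

- solid substrate is a solid; its amount is given per volume of the solution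
- at the start none of the solid substrate is in solution

- which of these holds the largest part of the solid substrate at the end of midnight (solid substrate / first product / double product)
- which of these holds the largest part of the solid substrate at the end of spring (solid substrate / first product / double product)
- first product at the end of midnight, in percent of the solid substrate charged

**The solid.** Ochre's solid reads 0% at 1.00 min, earlier than the asked time, so I expect solid substrate to be gone from both new flasks by their end.

**The constant.** Amber carries more reagent than solid substrate, so I treat its fall of first product as roughly pseudo-first-order. Its first two readings give 0.0300 L mol⁻¹ s⁻¹ for the doubling constant, the fall in the logarithm of first product per unit time and per unit concentration of reagent.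

**The exposure.** Multiply that constant by the reagent charge, the mean fraction of that charge still present, and the time. At an exposure of 0.693, first product made at the start, if doubling is what uses it, equals the double product made from it.

**Two rounds.** With the fraction at 1, midnight's exposure is 0.720, too close to that line for readings with this scatter. But if first product stays ahead of double product, each solid substrate taken up uses about one reagent, and midnight's charges are equal. Reagent should therefore fall a long way during midnight, and I put the mean fraction back in as 0.5. The exposure becomes 0.360, below the line, so I would charge midnight unchanged and expect first product near ochre's final 27.1%. Spring, even at that fraction, reaches 1.44, above the line, so I expect double product to lead there.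

**Forecast, result.** The forecast answers solid substrate for midnight, double product for spring and 30% of first product at the end of midnight (from 22% to 38%), with “substrate (mostly dissolved) the largest part”. Midnight ends with 24.7% first product, 6.40% double product and 0% solid substrate; spring ends with 48.9% double product and 10.6% first product.

    starting material + reagent → first product (k = 0.200 L mol⁻¹ s⁻¹)
    reagent + first product → double product (k = 0.0290 L mol⁻¹ s⁻¹)
    solid substrate ⇌ starting material, rate k3*(cs3 - [starting material]) while solid is left; crystals form when [starting material] > cs3 (solubility = 0.100 M, k = 0.0670 s⁻¹)
    first product ⇌ isomer of the product (K = 2.90, k = 0.0190 s⁻¹)
    starting material → decomposition product (k = 1.20 × 10⁻⁴ s⁻¹)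

**The neighbour.** Midnight keeps 16% of its reagent, so taking the mean of start and end gives an exposure of 0.419, below the line. The neighbour charged with 0.40 M of reagent keeps 48%, and the same reckoning gives 1.33, above the line. That neighbour ends with double product at 30.3%, ahead of first product at 18.2%.

The numbers in the tables were generated by integration from invented constants, noise included.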